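**Retrosynthetic overview**

1. The target comes from a bis-silylated macrolactone core by freeing the C8 hydroxyl, esterifying it with (2S,3R)-2,3-dimethyloxirane-2-carboxylic acid (Sharpless epoxidation of tiglyl alcohol, then oxidation) and removing the C9 silyl ether.
2. Key disconnection of the core: C6–C7 and C11–C12 together. The α-methylene-γ-butyrolactone (ring O–C6–C7–C11–C12, exocyclic C11=C13) is the enabling feature: C13=C11 with ring carbon C7 is a terminal allene (C13=C11=C7), the carboxyl carbon C12 with its carbonyl oxygen is CO2, and C6 with the ring oxygen is an aldehyde. A nickel-mediated carboxylative allylation joins the three and closes the ten-membered carbocycle in the same operation; the ring-cis C1=C10 enoate and the trans C4–C5 oxirane fold the chain.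
3. The open-chain allenyl epoxy aldehyde comes from a Nozaki–Hiyama–Kishi union at C9–C10 of a (Z)-α-iodo enoate (C1–C6, C10, C14, C15; from geranyl acetate) with an α-silyloxy allenyl aldehyde (C7–C9, C11, C13; from (R)-glyceraldehyde acetonide), then Sharpless epoxidation and oxidation at C6.
4. Stereochemistry: C8 is bought, C4/C5 and the two side-chain centres are set by tartrate catalysis, C9 is relayed from C8, and C6/C7 are relayed in the key step. Ring order: C4–C5 oxirane, then carbocycle and γ-lactone together, side-chain oxirane made separately and attached last.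

Key step: step 13

Remark: germacrane numbering is used for all intermediates (C1=C10 enoate, C4–C5 oxirane, C6 lactone O-carbon, C7, C8 acyloxy carbon, C9 carbinol, C11=C13 methylene, C12 lactone carbonyl, C14 ester carbon, C15 methyl); the side-chain acid is taken exactly as drawn, i.e. the (2S,3R) oxirane of tiglic acid; geranyl acetate, (R)-2,3-O-isopropylideneglyceraldehyde and (E)-2-methylbut-2-en-1-ol are taken as commercial.

Step 1
Reactants: 1 geranyl acetate [(2E)-3,7-dimethylocta-2,6-dien-1-yl acetate]
Product: 3 (2E)-3-methyl-6-oxohex-2-en-1-yl acetate, via ozonide 2 (not isolated)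
Conditions: O3 (1.0 equiv), CH2Cl2, −78 °C; then Me2S, −78 °C to rt
Reagents that add atoms: ozone, [O-][O+]=O
Why: Chemoselective ozonolysis, because the electron-rich terminal trisubstituted alkene reacts much faster than the 2,3-alkene that is deactivated by the allylic acetate, and dimethyl sulfide reduces the ozonide to the aldehyde; no stereocentre is formed.

Step 2
Reactants: 3 (2E)-3-methyl-6-oxohex-2-en-1-yl acetate
Product: 4 methyl (2Z,6E)-8-acetoxy-2-iodo-6-methylocta-2,6-dienoate
Conditions: Ph3P=CHCO2Me, N-iodosuccinimide, CH2Cl2, −20 °C; then 3, K2CO3, rt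
Reagents that add atoms: methyl (triphenylphosphoranylidene)acetate, COC(=O)C=P(c1ccccc1)(c1ccccc1)c1ccccc1; N-iodosuccinimide, O=C1CCC(=O)N1I
Why: Tandem ylide iodination–Wittig olefination, in which the stabilised iodo ylide should place the ester trans to the alkyl chain so that iodine ends cis to C2, the (Z)-iodide needed for the ring-cis C1=C10 enoate.

Step 3
Reactants: 5 (R)-2,2-dimethyl-1,3-dioxolane-4-carbaldehyde [(R)-2,3-O-isopropylideneglyceraldehyde]
Product: 6 (S)-4-ethynyl-2,2-dimethyl-1,3-dioxolane
Conditions: dimethyl (1-diazo-2-oxopropyl)phosphonate, K2CO3, MeOH, 0 °C to rt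
Reagents that add atoms: dimethyl (1-diazo-2-oxopropyl)phosphonate, CC(=O)C(=[N+]=[N-])P(=O)(OC)OC
Why: Ohira–Bestmann (Seyferth–Gilbert) homologation turns the aldehyde into the terminal alkyne under mild carbonate conditions that should leave the dioxolane centre (future C8) untouched, the descriptor changing from R to S only by priority.

Step 4
Reactants: 6 (S)-4-ethynyl-2,2-dimethyl-1,3-dioxolane
Product: 8 (S)-2,2-dimethyl-4-(propa-1,2-dien-1-yl)-1,3-dioxolane, via propargylic amine 7 (not isolated)
Conditions: (CH2O)n, CuI (0.5 equiv), dicyclohexylamine, 1,4-dioxane, reflux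
Reagents that add atoms: formaldehyde (as paraformaldehyde), C=O
Why: Crabbé homologation, in which the Mannich-derived propargylic amine undergoes copper-mediated 1,5-hydride shift and loss of the imine to give the terminal allene that will become C7=C11=C13, without touching the stereocentre.

Step 5
Reactants: 8 (S)-2,2-dimethyl-4-(propa-1,2-dien-1-yl)-1,3-dioxolane
Product: 9 (2S)-penta-3,4-diene-1,2-diol
Conditions: AcOH/H2O 4:1, 40 °C
Reagents that add atoms: none
Why: Mild acid hydrolysis of the acetonide (acetal cleavage) frees the diol, and the allenyl carbinol centre is not affected by dilute protic acid.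

Step 6
Reactants: 9 (2S)-penta-3,4-diene-1,2-diol
Product: 10 (2S)-1,2-bis(triethylsilyloxy)penta-3,4-diene
Conditions: Et3SiCl, imidazole, DMF, 0 °C to rt
Reagents that add atoms: chlorotriethylsilane, CC[Si](Cl)(CC)CC
Why: Standard imidazole-promoted silylation of both hydroxyls, with no change at the stereocentre.

Step 7
Reactants: 10 (2S)-1,2-bis(triethylsilyloxy)penta-3,4-diene
Product: 11 (2S)-2-(triethylsilyloxy)penta-3,4-dienal
Conditions: (COCl)2, DMSO, CH2Cl2, −78 to −40 °C; then Et3N, −78 to 0 °C
Reagents that add atoms: none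
Why: Swern conditions cleave and oxidise a primary triethylsilyl ether selectively while the secondary one survives (oxidative deprotection), giving the α-silyloxy aldehyde directly; it should be used at once to avoid enolisation at C8.

Step 8
Reactants: 4 methyl (2Z,6E)-8-acetoxy-2-iodo-6-methylocta-2,6-dienoate; 11 (2S)-2-(triethylsilyloxy)penta-3,4-dienal
Product: 12 methyl (2E,6E)-8-acetoxy-2-[(1R,2S)-1-hydroxy-2-(triethylsilyloxy)penta-3,4-dien-1-yl]-6-methylocta-2,6-dienoate
Conditions: CrCl2 (6 equiv), NiCl2 (1 mol %), DMSO, rt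
Reagents that add atoms: none
Why: Nozaki–Hiyama–Kishi coupling, in which the alkenylchromium formed with retention of the iodide geometry (C9 cis to C2) should add to the aldehyde in the Felkin–Anh sense, anti to the C8 silyloxy group, setting C9 as R.

Step 9
Reactants: 12 (C9 alcohol)
Product: 13 methyl (2E,6E)-8-acetoxy-2-[(1R,2S)-1-(tert-butyldimethylsilyloxy)-2-(triethylsilyloxy)penta-3,4-dien-1-yl]-6-methylocta-2,6-dienoate
Conditions: TBSOTf, 2,6-lutidine, CH2Cl2, −78 °C
Reagents that add atoms: tert-butyldimethylsilyl trifluoromethanesulfonate, CC(C)(C)[Si](C)(C)OS(=O)(=O)C(F)(F)F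
Why: Silyl triflate with a hindered base silylates the hindered allylic C9 hydroxyl at low temperature without base-induced silyl migration from C8.

Step 10
Reactants: 13 (C6 acetate)
Product: 14 methyl (2E,6E)-2-[(1R,2S)-1-(tert-butyldimethylsilyloxy)-2-(triethylsilyloxy)penta-3,4-dien-1-yl]-8-hydroxy-6-methylocta-2,6-dienoate
Conditions: K2CO3 (0.2 equiv), MeOH, 0 °C
Reagents that add atoms: none
Why: Catalytic methanolysis removes the allylic acetate, while the methyl ester is degenerate toward methoxide and the secondary silyl ethers should survive at 0 °C.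

Step 11
Reactants: 14 (C6 allylic alcohol)
Product: 15 methyl (2E)-2-[(1R,2S)-1-(tert-butyldimethylsilyloxy)-2-(triethylsilyloxy)penta-3,4-dien-1-yl]-5-[(2R,3R)-3-(hydroxymethyl)-2-methyloxiran-2-yl]pent-2-enoate
Conditions: Ti(OiPr)4, D-(−)-diethyl tartrate, t-BuOOH, 4 Å MS, CH2Cl2, −20 °C
Reagents that add atoms: tert-butyl hydroperoxide, CC(C)(C)OO
Why: Sharpless asymmetric epoxidation touches only the alkene of the primary allylic alcohol, and D-(−)-tartrate sets C4 and C5 as 4R,5R under catalyst control (trans oxirane from the E-alkene).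

Step 12
Reactants: 15 (epoxy alcohol)
Product: 16 methyl (2E)-2-[(1R,2S)-1-(tert-butyldimethylsilyloxy)-2-(triethylsilyloxy)penta-3,4-dien-1-yl]-5-[(2R,3S)-3-formyl-2-methyloxiran-2-yl]pent-2-enoate
Conditions: Dess–Martin periodinane, pyridine, CH2Cl2, 0 °C to rt
Reagents that add atoms: none
Why: Dess–Martin oxidation gives the α,β-epoxy aldehyde under buffered conditions, and its α-hydrogen sits on the oxirane and does not enolise, so C5 is kept.

Step 13
Reactants: 16 (allenyl epoxy aldehyde)
Product: 19 macrolactone core with C8–OSiEt3 and C9–OSi(t-Bu)Me2 (ring stereocentres as in the target), via oxanickelacycle 17 (not isolated), via hydroxy acid 18 (not isolated)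
Conditions: Ni(cod)2 [bis(cycloocta-1,5-diene)nickel] (1.5 equiv), DBU (4 equiv), CO2 (1 atm), THF, 0 °C, slow addition of 16 (10 h, 2 mM); 0.5 M aq. HCl, 0 °C; then EDC·HCl, DMAP (cat.), CH2Cl2, 0 °C to rt
Reagents that add atoms: carbon dioxide, O=C=O
Why: Proposed new method: DBU-ligated zerovalent nickel couples the terminal allene of 16 with CO2 by oxidative cyclisation at the unsubstituted C11=C13 bond, the CO2 carbon bonding to the central allene carbon C11 and nickel to C13, which gives the divalent-nickel 2-carboxylatoallyl species 17; its substituted terminus C7 then adds to the tethered aldehyde C6 through a six-membered chair transition state, and protonation followed by carbodiimide lactonisation of 18 gives 19. The closest known reaction type is the nickel-mediated sequential addition of CO2 and an aldehyde to a terminal allene (between separate partners and for five- and six-membered rings), combined with intramolecular Nozaki–Hiyama/Barbier allylations that close ten-membered germacrane rings at C6–C7; what is new is the use of the nickel carboxylate allyl for the ten-membered closure. The carbocycle closes by a 10-exo-trig addition to the carbonyl and the lactone by a 5-exo-trig acyl substitution at C12. C6 and C7 are created together: the chair with the E-configured allyl terminus and both ring arms (C5 and C8) pseudo-equatorial fixes the 6,7-trans relationship, and the facial sense (6S,7S) is expected from the macrocycle, because only the fold with the C8 silyloxy group and the oxirane oxygen pointing outward lets the ring-cis C1=C10 enoate and the trans C4–C5 oxirane span the two ends. The step needs CO2 capture to outrun direct nickel–aldehyde or nickel–enoate chemistry (CO2-saturated solution, slow addition, hindered trisubstituted enoate), attack through C7 and not C13 (closed transition state with nickel on the unsubstituted terminus) and ring closure over oligomerisation (2 mM, chain pre-bent by the cis enoate).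

Step 14
Reactants: 19 (bis-silylated macrolactone)
Product: 20 macrolactone with free C8–OH and C9–OSi(t-Bu)Me2
Conditions: HF·pyridine, pyridine, THF, 0 °C
Reagents that add atoms: none
Why: Buffered HF·pyridine cleaves the secondary triethylsilyl ether much faster than the secondary tert-butyldimethylsilyl ether (selective desilylation), and no stereocentre is touched.

Step 15
Reactants: 21 (E)-2-methylbut-2-en-1-ol (tiglyl alcohol)
Product: 22 [(2R,3R)-2,3-dimethyloxiran-2-yl]methanol
Conditions: Ti(OiPr)4, D-(−)-diethyl tartrate, t-BuOOH, 4 Å MS, CH2Cl2, −20 °C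
Reagents that add atoms: tert-butyl hydroperoxide, CC(C)(C)OO
Why: Sharpless asymmetric epoxidation of the E-trisubstituted allylic alcohol sets both side-chain centres under catalyst control, D-(−)-tartrate giving the (2R,3R) epoxy alcohol with the two methyl groups cis.

Step 16
Reactants: 22 [(2R,3R)-2,3-dimethyloxiran-2-yl]methanol
Product: 24 (2S,3R)-2,3-dimethyloxirane-2-carboxylic acid, via epoxy aldehyde 23 (not isolated)
Conditions: TEMPO (cat.), PhI(OAc)2 (2.2 equiv), MeCN/H2O 1:1, rt
Reagents that add atoms: water, O
Why: Oxoammonium (TEMPO) oxidation in aqueous acetonitrile takes the primary alcohol through the aldehyde hydrate to the acid without opening the oxirane, the C2 descriptor changing from R to S only by priority.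

Step 17
Reactants: 20 (C8 alcohol); 24 (2S,3R)-2,3-dimethyloxirane-2-carboxylic acid
Product: 26 C8 ester of 20 with the (2S,3R)-epoxy acid (C9 still silylated), via mixed anhydride 25 (not isolated)
Conditions: 2,4,6-trichlorobenzoyl chloride, Et3N, toluene, rt; then 20, DMAP, toluene, rt to 40 °C
Reagents that add atoms: none
Why: Yamaguchi esterification, in which DMAP transfers the acyl group of the mixed anhydride to the only free hydroxyl (C8) without affecting any stereocentre.

Step 18
Reactants: 26 (C9 silyl ether)
Product: 27 CNP0262846.1 (target)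
Conditions: HF·pyridine, pyridine, THF, 0 °C to rt
Reagents that add atoms: none
Why: Fluoride-mediated desilylation under acidic, non-basic conditions should free the C9 hydroxyl without C8-to-C9 acyl migration and without opening the two oxiranes.

**Compound list**

1 | geranyl acetate | CC(=O)OC/C=C(\C)CCC=C(C)C | starting material
2 | (2E)-5-(5,5-dimethyl-1,2,4-trioxolan-3-yl)-3-methylpent-2-en-1-yl acetate (ozonide) | CC(=O)OC/C=C(\C)CCC1OOC(C)(C)O1 | intermediate
3 | (2E)-3-methyl-6-oxohex-2-en-1-yl acetate | CC(=O)OC/C=C(\C)CCC=O | intermediate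
4 | methyl (2Z,6E)-8-acetoxy-2-iodo-6-methylocta-2,6-dienoate | COC(=O)/C(I)=C/CC/C(C)=C/COC(C)=O | intermediate
5 | (R)-2,2-dimethyl-1,3-dioxolane-4-carbaldehyde | O=C[C@H]1COC(C)(C)O1 | starting material
6 | (S)-4-ethynyl-2,2-dimethyl-1,3-dioxolane | C#C[C@H]1COC(C)(C)O1 | intermediate
7 | N,N-dicyclohexyl-3-[(4S)-2,2-dimethyl-1,3-dioxolan-4-yl]prop-2-yn-1-amine | C1CCCCC1N(CC#C[C@H]1COC(C)(C)O1)C1CCCCC1 | intermediate
8 | (S)-2,2-dimethyl-4-(propa-1,2-dien-1-yl)-1,3-dioxolane | C=C=C[C@H]1COC(C)(C)O1 | intermediate
9 | (2S)-penta-3,4-diene-1,2-diol | C=C=C[C@H](O)CO | intermediate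
10 | (2S)-1,2-bis(triethylsilyloxy)penta-3,4-diene | C=C=C[C@H](O[Si](CC)(CC)CC)CO[Si](CC)(CC)CC | intermediate
11 | (2S)-2-(triethylsilyloxy)penta-3,4-dienal | C=C=C[C@H](O[Si](CC)(CC)CC)C=O | intermediate
12 | methyl (2E,6E)-8-acetoxy-2-[(1R,2S)-1-hydroxy-2-(triethylsilyloxy)penta-3,4-dien-1-yl]-6-methylocta-2,6-dienoate | C=C=C[C@H](O[Si](CC)(CC)CC)[C@H](O)/C(C(=O)OC)=C\CC/C(C)=C/COC(C)=O | intermediate
13 | 9-O-tert-butyldimethylsilyl ether of 12 | C=C=C[C@H](O[Si](CC)(CC)CC)[C@H](O[Si](C)(C)C(C)(C)C)/C(C(=O)OC)=C\CC/C(C)=C/COC(C)=O | intermediate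
14 | C6 allylic alcohol (13 without the acetyl group) | C=C=C[C@H](O[Si](CC)(CC)CC)[C@H](O[Si](C)(C)C(C)(C)C)/C(C(=O)OC)=C\CC/C(C)=C/CO | intermediate
15 | (4R,5R)-epoxy alcohol: methyl (2E)-2-[(1R,2S)-1-(tert-butyldimethylsilyloxy)-2-(triethylsilyloxy)penta-3,4-dien-1-yl]-5-[(2R,3R)-3-(hydroxymethyl)-2-methyloxiran-2-yl]pent-2-enoate | C=C=C[C@H](O[Si](CC)(CC)CC)[C@H](O[Si](C)(C)C(C)(C)C)/C(C(=O)OC)=C\CC[C@@]1(C)O[C@@H]1CO | intermediate
16 | allenyl epoxy aldehyde: methyl (2E)-2-[(1R,2S)-1-(tert-butyldimethylsilyloxy)-2-(triethylsilyloxy)penta-3,4-dien-1-yl]-5-[(2R,3S)-3-formyl-2-methyloxiran-2-yl]pent-2-enoate | C=C=C[C@H](O[Si](CC)(CC)CC)[C@H](O[Si](C)(C)C(C)(C)C)/C(C(=O)OC)=C\CC[C@@]1(C)O[C@@H]1C=O | intermediate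
17 | oxanickelacycle: five-membered divalent-nickel carboxylate–allyl metallacycle Ni–C13H2–C11(=C7H–)–C12(=O)–O–Ni from 16, E at C11=C7, DBU ligands omitted | O=C1O[Ni]C/C1=C/[C@H](O[Si](CC)(CC)CC)[C@H](O[Si](C)(C)C(C)(C)C)/C(C(=O)OC)=C\CC[C@@]2(C)O[C@@H]2C=O | intermediate
18 | hydroxy acid: ten-membered carbocycle with C6–OH and C7–C(=CH2)CO2H, all centres as in 19 | C=C(C(=O)O)[C@@H]1[C@H](O[Si](CC)(CC)CC)[C@H](O[Si](C)(C)C(C)(C)C)/C(C(=O)OC)=C\CC[C@@]2(C)O[C@@H]2[C@H]1O | intermediate
19 | macrolactone core, 8-O-triethylsilyl, 9-O-tert-butyldimethylsilyl; C4, C5, C6, C7, C8, C9 as in the target | C=C1C(=O)O[C@H]2[C@H]1[C@H](O[Si](CC)(CC)CC)[C@H](O[Si](C)(C)C(C)(C)C)/C(C(=O)OC)=C\CC[C@@]1(C)O[C@H]21 | intermediate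
20 | macrolactone core with free C8–OH, 9-O-tert-butyldimethylsilyl | C=C1C(=O)O[C@H]2[C@H]1[C@H](O)[C@H](O[Si](C)(C)C(C)(C)C)/C(C(=O)OC)=C\CC[C@@]1(C)O[C@H]21 | intermediate
21 | (E)-2-methylbut-2-en-1-ol | C/C=C(\C)CO | starting material
22 | [(2R,3R)-2,3-dimethyloxiran-2-yl]methanol | OC[C@@]1(C)O[C@@H]1C | intermediate
23 | (2S,3R)-2,3-dimethyloxirane-2-carbaldehyde | O=C[C@@]1(C)O[C@@H]1C | intermediate
24 | (2S,3R)-2,3-dimethyloxirane-2-carboxylic acid | OC(=O)[C@@]1(C)O[C@@H]1C | intermediate
25 | (2S,3R)-2,3-dimethyloxirane-2-carboxylic 2,4,6-trichlorobenzoic anhydride | O=C(OC(=O)[C@@]1(C)O[C@@H]1C)c1c(Cl)cc(Cl)cc1Cl | intermediate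
26 | 9-O-tert-butyldimethylsilyl ether of the target | C=C1C(=O)O[C@H]2[C@H]1[C@H](OC(=O)[C@@]1(C)O[C@@H]1C)[C@H](O[Si](C)(C)C(C)(C)C)/C(C(=O)OC)=C\CC[C@@]1(C)O[C@H]21 | intermediate
27 | CNP0262846.1 | C=C1C(=O)O[C@H]2[C@H]1[C@H](OC(=O)[C@@]1(C)O[C@@H]1C)[C@H](O)/C(C(=O)OC)=C\CC[C@@]1(C)O[C@H]21 | target

**Totals**

Total step count: 18. Longest linear sequence: 14 steps (steps 3–14, 17, 18, from 5).

**Steps most likely to fail**

Step 13 (Proposed new method). What may go wrong: CO2 capture by the allene is outrun by nickel-mediated coupling of the allene with the aldehyde or the enoate, or by oligomerisation; the allyl reacts through C13; or the ring closes with the other facial sense. The fallback uses known chemistry and forms the same two bonds in two stages. It sets out from 15. Addition of Br2 (CH2Cl2, −78 °C) across the allene should give the 2,3-dibromoalkene F1 (either C7 epimer, or the allylic regioisomer, leads to the same allylchromium). Dess–Martin oxidation then gives the dibromo epoxy aldehyde F2. CrCl2 in THF at high dilution effects an intramolecular 2-bromoallyl Barbier (Nozaki–Hiyama) addition that closes the ten-membered ring to the bromovinyl carbinol F3. Carbonylative lactonisation with Pd(PPh3)4, CO (1 atm) and Et3N in MeCN at 60 °C comes back to the route at 19.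

Step 8. What may go wrong: low Felkin–Anh facial selectivity in the addition to the α-silyloxy aldehyde, so that 12 forms as a C9 epimer mixture. The fallback sets C9 by reagent control instead of substrate control. It sets out from 12 as the epimer mixture. Dess–Martin oxidation gives the alkylidene β-keto ester F4. Reduction with a CBS oxazaborolidine (the enantiomer that delivers hydride to give the 9R carbinol) and catecholborane at −78 °C comes back to the route at 12 as one C9 epimer.

Step 17. What may go wrong: slow acyl transfer from the α-quaternary epoxy acid to the hindered C8 hydroxyl, leaving time for decomposition of the activated acid or for translactonisation of the free hydroxyl onto the C14 ester. The fallback attaches an unhindered acid and builds the oxirane afterwards. It sets out from 20. Yamaguchi acylation with tiglic acid gives the C8 tiglate F5. Shi-type asymmetric epoxidation of the tiglate double bond with a chiral dioxirane (fructose-derived ketone for α,β-unsaturated esters, KHSO5; enantiomer chosen for the (2S,3R) oxirane) comes back to the route at 26.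

**Further compounds**

F1 | step 13 | 15 with the allene converted into CH(Br)–C(Br)=CH2 (C7 unassigned; all other centres as in 15) | C=C(Br)C(Br)[C@H](O[Si](CC)(CC)CC)[C@H](O[Si](C)(C)C(C)(C)C)/C(C(=O)OC)=C\CC[C@@]1(C)O[C@@H]1CO
F2 | step 13 | epoxy aldehyde from F1 (C6 aldehyde; other centres as in F1) | C=C(Br)C(Br)[C@H](O[Si](CC)(CC)CC)[C@H](O[Si](C)(C)C(C)(C)C)/C(C(=O)OC)=C\CC[C@@]1(C)O[C@@H]1C=O
F3 | step 13 | ten-membered carbocycle with C6–OH and C7–C(Br)=CH2 (centres as in 18) | C=C(Br)[C@@H]1[C@H](O[Si](CC)(CC)CC)[C@H](O[Si](C)(C)C(C)(C)C)/C(C(=O)OC)=C\CC[C@@]2(C)O[C@@H]2[C@H]1O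
F4 | step 8 | methyl (2E,6E)-8-acetoxy-6-methyl-2-[(2S)-2-(triethylsilyloxy)penta-3,4-dienoyl]octa-2,6-dienoate | C=C=C[C@H](O[Si](CC)(CC)CC)C(=O)/C(C(=O)OC)=C\CC/C(C)=C/COC(C)=O
F5 | step 17 | C8 (E)-2-methylbut-2-enoate (tiglate) of 20 | C=C1C(=O)O[C@H]2[C@H]1[C@H](OC(=O)/C(C)=C/C)[C@H](O[Si](C)(C)C(C)(C)C)/C(C(=O)OC)=C\CC[C@@]1(C)O[C@H]21
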